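At 15 h, the time we read the three new flasks, we want to know how much of the Q has reacted and how that moves with the equivalents of X.

the same everywhere: Q 0.050 M (fed, over 8.0 h)
- summer: X 0.76 equiv; run made earlier; the fed solution adds 1.0 times the starting volume
- midnight: X 1.3 equiv; run made earlier; the fed solution adds 1.0 times the starting volume
- Saturday's: X 1.10 equiv; the fed solution adds 1.0 times the starting volume; time 15 h
- Sunday's: X 1.40 equiv; the fed solution adds 1.0 times the starting volume; time 15 h
- Thursday's: X 1.80 equiv; the fed solution adds 1.0 times the starting volume; time 15 h

- summer (time / h: Q / %, J / %): 1.33: 15.3, 0; 4.00: 46.5, 2.6; 8.00: 93.8, 7.3; 10.0: 88.7, 11.2; 15.0: 84.2, 14.9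
- midnight (time / h: Q / %, J / %): 1.33: 16.1, 1.6; 2.50: 29.9, 2.7; 4.00: 45.7, 4.2; 8.00: 86.4, 11.4; 15.0: 74.7, 23.3

(scatter of a reading: 1 percentage point)

- charges are per starting volume, the dose included; the dosed solution carries all of it
- the numbers in the tables scatter with a standard deviation of 1 percentage point
- what may be going on: Q + X -> Z + J; X + Z <-> L
- percentages count the whole charge, also what has not yet gone in

- part of the Q that has reacted at the end, Saturday's
- part of the Q that has reacted at the end, Sunday's
- part of the Q that has reacted at the end, Thursday's
- what raising the equivalents of X from its lowest to its highest value here does to the part of the Q that has reacted (changes below 5 percentage points count as none) (no change / it falls / it rises)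

Which numbers must we know well? The charge of Q, the dosing time and the feed volume match the earlier runs, so they cancel when flasks are compared. The equivalents of X are what differ, so we compare the two runs at one moment. At 8.00 h midnight's J stands 1.56 times summer's, and at 15.0 h it stands 1.56 times. As read, and within the scatter, that comparison holds from the end of the dose to the last reading, and it reads below the equivalents ratio of 1.71. So J looks roughly first order in X, and we carry one quantity: the yield per equivalent, J at the reading time divided by the equivalents of X charged.

An error of 1 percentage point in midnight's last J moves Thursday's estimate by 1.4 points. The same error in summer's moves it by 2.4 points, so we take midnight's reading. The worry is midnight's Q column, which puts the reacted part at 25.3%, against 23.3% as J. Using it would raise Thursday's by 2.8 points. We stay with J.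

The yield per equivalent is 17.9%. That gives 19.7% for Saturday's, 25.1% for Sunday's and 32.3% for Thursday's. The rise of 13 points exceeds the 5 points that counts as a change.

The forecast reads 20.5%, 25.5% and 31.5%, and it rises, on the ground that “J scales with X”. Ours lies 0.80 points lower on Saturday's and 0.80 points higher on Thursday's.

The flasks give 20.8%, 25.8% and 31.9%, and the verdict is "it rises", by 11 points.

    Q + X → Z + J (k = 0.910 L mol⁻¹ h⁻¹)
    X + Z ⇌ L, settled at all times (K = 1300 L mol⁻¹)

Thursday's works out at 17.7% per equivalent, against our 17.9%. The neighbouring flask is Saturday's with 4.40 equiv of X, where the same reckoning gives 78.8%. That flask reaches 61.4%, or 14.0% per equivalent. At its end it holds 38.6% of the Q unreacted and 72% of its X unbound.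

The numbers in the tables stem from a simulated flask with made-up constants; noise was put on by code.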